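**Plan**

- Cuts (germacrane numbering: C1 ketone, C3 and C10 carbinols, C4=C5 alkene, C6 lactone carbinol, C8 ester carbinol, C11=C13 methylene, C12 lactone carbonyl): C3–C4 of the ten-membered ring (aldehyde + Z-vinyl iodide), C11=C13 (phosphonate + formaldehyde), C7–C11 of the γ-lactone (O6-tethered phosphonoacetate carbanion + C7–C8 epoxide), C6–C7 (alkenylzinc + iodoenal), then C8–C9 and C1–C2 (acetylide and diazoacetate onto the glycidol-derived C9–C10–C1 unit).
- Forward: the C1–C3/C7–C10 alkyne is built from (S)-2-methylglycidol and joined at C6–C7 to the C4–C6 iodoenal from but-2-yn-1-ol; the γ-lactone ring closes first (step 13), the ten-membered carbocycle last (step 17).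
- Enabling feature: the contiguous C6–O, C7–C11, C8–O triad on the trans-fused lactone ring is, read backwards, an erythro C6 carbinol beside a trans C7–C8 epoxide, whose C7 is reached through a five-membered transition state by a carbon hung on O6.
- Stereochemistry: C10 from (S)-2-methylglycidol; C6 from ligand-controlled alkenylzinc addition, secured together with C7/C8 by Sharpless epoxidation with D-(−)-DIPT; C7 inverted stereospecifically and C8 retained in the key step; C3 by substrate control in the ring closure; 4Z from hydroxyl-directed hydroalumination–iodination.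

Key step: step 13

Remark: the C11 epimer drawn for 20 and 22 is the expected trans one; it is immaterial because C11 becomes sp2 in step 15.

**Route**

Step 1
Reactants: 1 but-2-yn-1-ol
Product: 3 (Z)-3-iodobut-2-en-1-ol, via cyclic alkenylalanate 2 (not isolated)
Conditions: NaAlH2(OCH2CH2OMe)2, THF, 0 °C to rt; then I2, THF, −78 °C to 0 °C
Reagents that add atoms: iodine ([I][I])
Why: hydroxyl-directed trans-hydroalumination of the propargylic alcohol places aluminium on C3 inside a five-membered alanate ring and iodinolysis of the C–Al bond with retention should give the Z-iodoalkene (hydroalumination–iodination of a propargylic alcohol).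

Step 2
Reactants: 3 (Z)-3-iodobut-2-en-1-ol
Product: 4 (Z)-3-iodobut-2-enal
Conditions: MnO2 (activated), CH2Cl2, rt, dark; used at once
Reagents that add atoms: none
Why: allylic oxidation on MnO2 is neutral and heterogeneous, so the Z geometry of the sensitive iodoenal should survive.

Step 3
Reactants: 5 (S)-2-methylglycidol
Product: 6 (R)-2-methylpent-4-yne-1,2-diol
Conditions: LiC≡CH·H2NCH2CH2NH2 (3 equiv), DMSO, 0 °C to rt; aq. NH4Cl
Reagents that add atoms: lithium acetylide, LiC≡CH, as its ethylenediamine complex ([Li+].[C-]#C)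
Why: SN2 opening of the epoxide at its unsubstituted CH2 by acetylide forms C8–C9 and leaves the quaternary carbinol carbon (C10) untouched, the descriptor changing only because the priorities change.

Step 4
Reactants: 6 (R)-2-methylpent-4-yne-1,2-diol
Product: 7 (R)-2-methyl-1,2-bis(triethylsilyloxy)pent-4-yne
Conditions: TESOTf (2.4 equiv), 2,6-lutidine, CH2Cl2, −78 °C to 0 °C
Reagents that add atoms: triethylsilyl trifluoromethanesulfonate (CC[Si](CC)(CC)OS(=O)(=O)C(F)(F)F)
Why: silyl triflate with a hindered pyridine base silylates the tertiary as well as the primary hydroxyl and leaves the terminal alkyne untouched.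

Step 5
Reactants: 7 bis(triethylsilyl) ether
Product: 8 (R)-2-methyl-2-(triethylsilyloxy)pent-4-ynal
Conditions: (COCl)2, DMSO, CH2Cl2, −78 to −30 °C; then Et3N, −78 °C to 0 °C
Reagents that add atoms: none
Why: under Swern conditions the chlorosulfonium salt cleaves a primary triethylsilyl ether and oxidises it in the same flask while the tertiary silyl ether is inert, and the resulting aldehyde has no α-hydrogen to lose (Swern oxidation of a primary silyl ether).

Step 6
Reactants: 8 α-silyloxy aldehyde
Product: 9 ethyl (R)-4-methyl-3-oxo-4-(triethylsilyloxy)hept-6-ynoate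
Conditions: N2CHCO2Et, SnCl2 (10 mol%), CH2Cl2, rt
Reagents that add atoms: ethyl diazoacetate (CCOC(=O)C=[N+]=[N-])
Why: in the Roskamp homologation the tin-activated aldehyde adds the diazo ester and a 1,2-hydride shift with loss of nitrogen should give the β-keto ester (C1 ketone, C2, C3 ester) in one step.

Step 7
Reactants: 9 β-keto ester
Product: 10 ethyl 2-{2-[(2R)-2-(triethylsilyloxy)pent-4-yn-2-yl]-1,3-dioxolan-2-yl}acetate
Conditions: (Me3SiOCH2)2, TMSOTf (5 mol%), CH2Cl2, −78 to −20 °C; pyridine quench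
Reagents that add atoms: 1,2-bis(trimethylsilyloxy)ethane (C[Si](C)(C)OCCO[Si](C)(C)C)
Why: Noyori ketalisation is driven by formation of hexamethyldisiloxane under aprotic conditions and is the usual answer for a hindered ketone that carries acid-labile silyl ethers.

Step 8
Reactants: 10 ketal ester
Product: 11 2-{2-[(2R)-2-(triethylsilyloxy)pent-4-yn-2-yl]-1,3-dioxolan-2-yl}ethan-1-ol
Conditions: LiAlH4, Et2O, 0 °C
Reagents that add atoms: none
Why: hydride reduction of the ester to the C3 primary alcohol should leave the ketal, the tertiary silyl ether and the isolated alkyne unchanged.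

Step 9
Reactants: 11 primary alcohol
Product: 12 triethyl(2-{2-[(2R)-2-(triethylsilyloxy)pent-4-yn-2-yl]-1,3-dioxolan-2-yl}ethoxy)silane
Conditions: TESCl, imidazole, CH2Cl2, 0 °C
Reagents that add atoms: chlorotriethylsilane (CC[Si](Cl)(CC)CC)
Why: routine silylation, the primary triethylsilyl ether being chosen because it can later be oxidised directly to the aldehyde beside the tertiary one.

Step 10
Reactants: 12 alkyne fragment; 4 (Z)-3-iodobut-2-enal
Product: 15 (2Z,4S,5E,8R)-2-iodo-8-(triethylsilyloxy)-8-{2-[2-(triethylsilyloxy)ethyl]-1,3-dioxolan-2-yl}nona-2,5-dien-4-ol, via alkenyl(dicyclohexyl)borane 13 (not isolated), via alkenyl(methyl)zinc 14 (not isolated)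
Conditions: Cy2BH, toluene, 0 °C to rt; Me2Zn, −78 °C; (−)-MIB (5 mol%), then 4, −20 °C to 0 °C; aq. NH4Cl
Reagents that add atoms: none
Why: syn-hydroboration gives the E-alkenylborane, boron-to-zinc exchange the alkenylzinc, and the amino-alkoxide zinc catalyst is expected to direct 1,2-addition to the Si face of the enal, forming C6–C7 and the (S)-carbinol at C6 (catalytic asymmetric alkenylzinc addition).

Step 11
Reactants: 15 bis-allylic alcohol
Product: 16 (1R,2Z)-3-iodo-1-{(2R,3R)-3-[(2R)-2-(triethylsilyloxy)-2-{2-[2-(triethylsilyloxy)ethyl]-1,3-dioxolan-2-yl}propyl]oxiran-2-yl}but-2-en-1-ol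
Conditions: Ti(OiPr)4 (20 mol%), D-(−)-DIPT (24 mol%), t-BuOOH (1.5 equiv), 4 Å MS, CH2Cl2, −20 °C
Reagents that add atoms: tert-butyl hydroperoxide (CC(C)(C)OO)
Why: in this Sharpless asymmetric epoxidation the D-(−)-tartrate complex should deliver oxygen to the E C7–C8 alkene of the (S)-carbinol on the face that gives the erythro epoxy alcohol (matched pair), while any C6 epimer and the electron-poor, Z-substituted iodoalkene react far more slowly, so the step also purges the minor epimer as in a kinetic resolution.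

Step 12
Reactants: 16 erythro epoxy alcohol; 17 diethylphosphonoacetic acid
Product: 18 (1R,2Z)-3-iodo-1-{(2S,3R)-3-[(2R)-2-(triethylsilyloxy)-2-{2-[2-(triethylsilyloxy)ethyl]-1,3-dioxolan-2-yl}propyl]oxiran-2-yl}but-2-en-1-yl (diethoxyphosphoryl)acetate
Conditions: DCC, DMAP (10 mol%), CH2Cl2, 0 °C to rt
Reagents that add atoms: none
Why: Steglich esterification acylates the secondary epoxy alcohol under neutral conditions, which avoids Payne rearrangement and premature deprotonation of the phosphonoacetate (the C7 descriptor changes by priority only).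

Step 13
Reactants: 18 epoxy phosphonoacetate
Product: 20 diethyl {(3S,4R,5S)-4-[(1R,3R)-1-hydroxy-3-(triethylsilyloxy)-3-{2-[2-(triethylsilyloxy)ethyl]-1,3-dioxolan-2-yl}butyl]-5-[(1Z)-2-iodoprop-1-en-1-yl]-2-oxooxolan-3-yl}phosphonate, via lithiated phosphonoacetate 19 (not isolated)
Conditions: LiN(SiMe3)2 (1.05 equiv), THF, −78 °C; then 0 to 45 °C; AcOH then aq. NH4Cl at −78 °C
Reagents that add atoms: none
Why: Proposed new method: LiN(SiMe3)2 deprotonates the phosphonoacetate of 18 to the lithium-chelated carbanion 19, whose C11 attacks the proximal epoxide carbon C7 from the side opposite the C7–O bond (SN2), forming C7–C11 and the γ-lactone and releasing the C8 alkoxide, which is at once protonated by the much more acidic α-phosphono lactone so that the product rests as an unreactive enolate with a free C8 hydroxyl until the quench. The closest known reactions are the intermolecular opening of epoxides by phosphonoacetate anions to α-phosphono-γ-lactones and the base-induced opening of 2,3-epoxy alcohol carbamates at C2 by the tethered nitrogen; the ester-tethered carbon version is the untested element. The lactone ring closes in the 5-exo-tet mode, and because the ring carbonyl lies inside the forming ring the carbanion must twist out of conjugation with it in the transition state, so the exocyclic phosphoryl group has to carry the stabilisation, which is why a phosphonate (also the later olefination handle) is used and why gentle warming is planned. C7 is set by stereospecific inversion of the epoxide carbon, C8 keeps its epoxide oxygen with retention, and C11 should settle trans to the C7 side chain by equilibration of the acidic α-position (it is erased in step 15). The step needs attack at C7 and not C8, secured by the three-atom O6–C12–C11 tether, which reaches C7 through a five-membered and C8 only through a six-membered endo transition state, and C- rather than O-alkylation, which lithium chelation of the enolate and phosphoryl oxygens in THF and the softness of the epoxide carbon should favour.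

Step 14
Reactants: 20 hydroxy phosphono lactone; 21 isovaleryl chloride
Product: 22 (1R,3R)-1-{(2S,3R,4S)-4-(diethoxyphosphoryl)-2-[(1Z)-2-iodoprop-1-en-1-yl]-5-oxooxolan-3-yl}-3-(triethylsilyloxy)-3-{2-[2-(triethylsilyloxy)ethyl]-1,3-dioxolan-2-yl}butyl 3-methylbutanoate
Conditions: pyridine, DMAP (10 mol%), CH2Cl2, 0 °C
Reagents that add atoms: none
Why: DMAP-catalysed acylation of the secondary C8 hydroxyl with a base too weak to deprotonate the α-phosphono lactone caps O8 before it can translactonise to the 8,12-olide.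

Step 15
Reactants: 22 acylated phosphono lactone
Product: 23 (1R,3R)-1-{(2S,3R)-2-[(1Z)-2-iodoprop-1-en-1-yl]-4-methylidene-5-oxooxolan-3-yl}-3-(triethylsilyloxy)-3-{2-[2-(triethylsilyloxy)ethyl]-1,3-dioxolan-2-yl}butyl 3-methylbutanoate
Conditions: aq. CH2O (37%), K2CO3, THF, 0 °C to rt
Reagents that add atoms: formaldehyde (C=O)
Why: Horner–Wadsworth–Emmons olefination of the α-phosphono lactone with formaldehyde under mild carbonate conditions should install the exocyclic C11=C13 methylene without touching the isovalerate or the silyl ethers.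

Step 16
Reactants: 23 α-methylene lactone
Product: 24 (1R,3R)-1-{(2S,3R)-2-[(1Z)-2-iodoprop-1-en-1-yl]-4-methylidene-5-oxooxolan-3-yl}-3-[2-(2-oxoethyl)-1,3-dioxolan-2-yl]-3-(triethylsilyloxy)butyl 3-methylbutanoate
Conditions: (COCl)2, DMSO, CH2Cl2, −78 to −35 °C; then Et3N, −78 °C to 0 °C
Reagents that add atoms: none
Why: as in step 5, Swern conditions convert the primary triethylsilyl ether at C3 directly into the aldehyde while the tertiary C10 silyl ether, the ketal and the enoate are spectators.

Step 17
Reactants: 24 iodo aldehyde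
Product: 25 (3R,4Z,6R,7R,8R,10R)-1,1-(ethylenedioxy)-3-hydroxy-8-(3-methylbutanoyloxy)-10-(triethylsilyloxy)germacra-4,11(13)-dien-12,6-olide
Conditions: CrCl2 (8 equiv), NiCl2 (2 mol%), DMSO, rt, 0.002 M, slow addition of 24
Reagents that add atoms: none
Why: in the Nozaki–Hiyama–Kishi reaction nickel-catalysed insertion into the C–I bond and transfer to chromium give an alkenylchromium species of retained Z geometry that adds only to the aldehyde under high dilution to form C3–C4 and the ten-membered ring, the C3 configuration resting on substrate control (attack on the aldehyde face left open when the C1 dioxolane and C10 silyloxy groups point away from the lactone), which is expected but not assured to give 3R.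

Step 18
Reactants: 25 protected macrocycle
Product: 26 (3R,4Z,6R,7R,8R,10R)-3,10-dihydroxy-8-(3-methylbutanoyloxy)-1-oxogermacra-4,11(13)-dien-12,6-olide (CNP0406522.1)
Conditions: 1 M aq. HCl–THF (1:3), 0 °C to rt
Reagents that add atoms: water (O)
Why: dilute aqueous acid should hydrolyse the tertiary triethylsilyl ether and the dioxolane (the C1 carbonyl oxygen comes from water) under conditions that the α-methylene lactone, the isovalerate and the β-hydroxy ketone tolerate at room temperature.

**Compound list**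

1 | but-2-yn-1-ol | CC#CCO | starting material
2 | sodium cyclic alkenylalanate (five-membered O–CH2–CH=C(CH3)–Al ring, two 2-methoxyethoxy groups on aluminium) | [Na+].CC1=CCO[Al-]1(OCCOC)OCCOC | intermediate
3 | (Z)-3-iodobut-2-en-1-ol | I/C(C)=C\CO | intermediate
4 | (Z)-3-iodobut-2-enal | I/C(C)=C\C=O | intermediate
5 | (S)-2-methylglycidol | OC[C@]1(C)OC1 | starting material
6 | (R)-2-methylpent-4-yne-1,2-diol | C#CC[C@@](C)(O)CO | intermediate
7 | (R)-2-methyl-1,2-bis(triethylsilyloxy)pent-4-yne | C#CC[C@@](C)(O[Si](CC)(CC)CC)CO[Si](CC)(CC)CC | intermediate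
8 | (R)-2-methyl-2-(triethylsilyloxy)pent-4-ynal | C#CC[C@@](C)(O[Si](CC)(CC)CC)C=O | intermediate
9 | ethyl (R)-4-methyl-3-oxo-4-(triethylsilyloxy)hept-6-ynoate | C#CC[C@@](C)(O[Si](CC)(CC)CC)C(=O)CC(=O)OCC | intermediate
10 | ethyl 2-{2-[(2R)-2-(triethylsilyloxy)pent-4-yn-2-yl]-1,3-dioxolan-2-yl}acetate | C#CC[C@@](C)(O[Si](CC)(CC)CC)C1(OCCO1)CC(=O)OCC | intermediate
11 | 2-{2-[(2R)-2-(triethylsilyloxy)pent-4-yn-2-yl]-1,3-dioxolan-2-yl}ethan-1-ol | C#CC[C@@](C)(O[Si](CC)(CC)CC)C1(OCCO1)CCO | intermediate
12 | triethyl(2-{2-[(2R)-2-(triethylsilyloxy)pent-4-yn-2-yl]-1,3-dioxolan-2-yl}ethoxy)silane | C#CC[C@@](C)(O[Si](CC)(CC)CC)C1(OCCO1)CCO[Si](CC)(CC)CC | intermediate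
13 | (E)-alkenyl(dicyclohexyl)borane (12 with Cy2B–CH=CH– in place of HC≡C–) | C1CCCCC1B(C1CCCCC1)/C=C/C[C@@](C)(O[Si](CC)(CC)CC)C1(OCCO1)CCO[Si](CC)(CC)CC | intermediate
14 | (E)-alkenyl(methyl)zinc (12 with MeZn–CH=CH– in place of HC≡C–) | C[Zn]/C=C/C[C@@](C)(O[Si](CC)(CC)CC)C1(OCCO1)CCO[Si](CC)(CC)CC | intermediate
15 | (2Z,4S,5E,8R)-2-iodo-8-(triethylsilyloxy)-8-{2-[2-(triethylsilyloxy)ethyl]-1,3-dioxolan-2-yl}nona-2,5-dien-4-ol | I/C(C)=C\[C@@H](O)/C=C/C[C@@](C)(O[Si](CC)(CC)CC)C1(OCCO1)CCO[Si](CC)(CC)CC | intermediate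
16 | (1R,2Z)-3-iodo-1-{(2R,3R)-3-[(2R)-2-(triethylsilyloxy)-2-{2-[2-(triethylsilyloxy)ethyl]-1,3-dioxolan-2-yl}propyl]oxiran-2-yl}but-2-en-1-ol (erythro epoxy alcohol) | I/C(C)=C\[C@@H](O)[C@H]1O[C@@H]1C[C@@](C)(O[Si](CC)(CC)CC)C1(OCCO1)CCO[Si](CC)(CC)CC | intermediate
17 | diethylphosphonoacetic acid | OC(=O)CP(=O)(OCC)OCC | starting material
18 | (1R,2Z)-3-iodo-1-{(2S,3R)-3-[(2R)-2-(triethylsilyloxy)-2-{2-[2-(triethylsilyloxy)ethyl]-1,3-dioxolan-2-yl}propyl]oxiran-2-yl}but-2-en-1-yl (diethoxyphosphoryl)acetate | I/C(C)=C\[C@@H](OC(=O)CP(=O)(OCC)OCC)[C@H]1O[C@@H]1C[C@@](C)(O[Si](CC)(CC)CC)C1(OCCO1)CCO[Si](CC)(CC)CC | intermediate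
19 | lithium salt of the α-carbanion of 18 (lithiated phosphonoacetate) | [Li+].I/C(C)=C\[C@@H](OC(=O)[CH-]P(=O)(OCC)OCC)[C@H]1O[C@@H]1C[C@@](C)(O[Si](CC)(CC)CC)C1(OCCO1)CCO[Si](CC)(CC)CC | intermediate
20 | diethyl {(3S,4R,5S)-4-[(1R,3R)-1-hydroxy-3-(triethylsilyloxy)-3-{2-[2-(triethylsilyloxy)ethyl]-1,3-dioxolan-2-yl}butyl]-5-[(1Z)-2-iodoprop-1-en-1-yl]-2-oxooxolan-3-yl}phosphonate | I/C(C)=C\[C@H]1OC(=O)[C@@H](P(=O)(OCC)OCC)[C@@H]1[C@H](O)C[C@@](C)(O[Si](CC)(CC)CC)C1(OCCO1)CCO[Si](CC)(CC)CC | intermediate
21 | isovaleryl chloride (3-methylbutanoyl chloride) | CC(C)CC(=O)Cl | starting material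
22 | (1R,3R)-1-{(2S,3R,4S)-4-(diethoxyphosphoryl)-2-[(1Z)-2-iodoprop-1-en-1-yl]-5-oxooxolan-3-yl}-3-(triethylsilyloxy)-3-{2-[2-(triethylsilyloxy)ethyl]-1,3-dioxolan-2-yl}butyl 3-methylbutanoate | I/C(C)=C\[C@H]1OC(=O)[C@@H](P(=O)(OCC)OCC)[C@@H]1[C@H](OC(=O)CC(C)C)C[C@@](C)(O[Si](CC)(CC)CC)C1(OCCO1)CCO[Si](CC)(CC)CC | intermediate
23 | (1R,3R)-1-{(2S,3R)-2-[(1Z)-2-iodoprop-1-en-1-yl]-4-methylidene-5-oxooxolan-3-yl}-3-(triethylsilyloxy)-3-{2-[2-(triethylsilyloxy)ethyl]-1,3-dioxolan-2-yl}butyl 3-methylbutanoate | I/C(C)=C\[C@H]1OC(=O)C(=C)[C@@H]1[C@H](OC(=O)CC(C)C)C[C@@](C)(O[Si](CC)(CC)CC)C1(OCCO1)CCO[Si](CC)(CC)CC | intermediate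
24 | (1R,3R)-1-{(2S,3R)-2-[(1Z)-2-iodoprop-1-en-1-yl]-4-methylidene-5-oxooxolan-3-yl}-3-[2-(2-oxoethyl)-1,3-dioxolan-2-yl]-3-(triethylsilyloxy)butyl 3-methylbutanoate | I/C(C)=C\[C@H]1OC(=O)C(=C)[C@@H]1[C@H](OC(=O)CC(C)C)C[C@@](C)(O[Si](CC)(CC)CC)C1(OCCO1)CC=O | intermediate
25 | (3R,4Z,6R,7R,8R,10R)-1,1-(ethylenedioxy)-3-hydroxy-8-(3-methylbutanoyloxy)-10-(triethylsilyloxy)germacra-4,11(13)-dien-12,6-olide | C=C1C(=O)O[C@@H]2/C=C(/C)[C@H](O)CC3(OCCO3)[C@](C)(O[Si](CC)(CC)CC)C[C@@H](OC(=O)CC(C)C)[C@@H]12 | intermediate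
26 | (3R,4Z,6R,7R,8R,10R)-3,10-dihydroxy-8-(3-methylbutanoyloxy)-1-oxogermacra-4,11(13)-dien-12,6-olide (CNP0406522.1) | C=C1C(=O)O[C@@H]2/C=C(/C)[C@H](O)CC(=O)[C@](C)(O)C[C@@H](OC(=O)CC(C)C)[C@@H]12 | target

**Count**

Total steps: 18. Longest linear sequence: 16 steps (5 to 26, steps 3–18); the iodoenal branch (steps 1–2) joins at step 10.

**Steps most likely to fail**

Step 13 (proposed new method). The ambident anion may alkylate on oxygen: the enolate oxygen can close a 2-alkylidene-1,3-dioxolane at C7 from the ground-state ester rotamer. C-attack may also be too slow because the ring carbonyl cannot stay conjugated in the transition state, and prolonged warming could allow phosphoryl migration to O8. The fallback uses known radical chemistry, sets out from 16 and returns at 23. O6 of 16 is alkylated (NaH, propargyl bromide, THF, 0 °C) to the propargyl ether of the epoxy alcohol F1. Nugent–RajanBabu opening of the epoxide with Cp2TiCl (trivalent titanium, made from Cp2TiCl2 and Zn) in THF breaks the C7–O bond homolytically, and the C7 radical cyclises 5-exo-dig onto the alkyne to give the 3-methylene-oxolane alcohol F2. C8 keeps its oxygen and C7 is set trans to the C6 substituent by the cyclisation. Acylation with 21 (pyridine, DMAP) gives the isovalerate F3, and allylic oxidation of the ring CH2 next to oxygen (CrO3·2C5H5N, CH2Cl2) gives the α-methylene lactone 23.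

Step 17. Facial selectivity at the aldehyde during closure of the ten-membered ring may be poor or reversed, and intermolecular coupling competes with cyclisation. The fallback sets out from the C3 epimer mixture of 25 and returns at 25. The mixture is oxidised (Dess–Martin periodinane, NaHCO3, CH2Cl2) to the C3 enone F4, and the carbonyl is reduced under reagent control by Corey–Bakshi–Shibata reduction ((S)-2-methyl-CBS-oxazaborolidine, catecholborane, toluene, −78 °C). The alkenyl side acts as the large group, which should give the 3R alcohol 25.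

Step 7. Ketalisation of a ketone flanked by a quaternary, silyloxy-bearing carbon may stall, and enol silylation of the β-keto ester or loss of the tertiary silyl ether may take over. The fallback introduces C1 already masked, sets out from 8 and returns at 11, bypassing steps 6–8. Aldehyde 8 is converted (propane-1,3-dithiol, BF3·OEt2, CH2Cl2, −20 °C) into the 1,3-dithiane F5. Double deprotonation (n-BuLi, 2.2 equiv, THF, −30 °C; the acetylide is inert to the epoxide without a Lewis acid) and Corey–Seebach alkylation with ethylene oxide give the hydroxyethyl dithiane F6. Thioketal-to-ketal exchange with PhI(O2CCF3)2 in ethylene glycol–MeCN then delivers the dioxolane alcohol 11.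

**Further compounds**

F1 | step 13 | propargyl ether of epoxy alcohol 16 (O6–CH2C≡CH) | I/C(C)=C\[C@@H](OCC#C)[C@H]1O[C@@H]1C[C@@](C)(O[Si](CC)(CC)CC)C1(OCCO1)CCO[Si](CC)(CC)CC
F2 | step 13 | (1R,3R)-1-{(2S,3R)-2-[(1Z)-2-iodoprop-1-en-1-yl]-4-methylideneoxolan-3-yl}-3-(triethylsilyloxy)-3-{2-[2-(triethylsilyloxy)ethyl]-1,3-dioxolan-2-yl}butan-1-ol | I/C(C)=C\[C@H]1OCC(=C)[C@@H]1[C@H](O)C[C@@](C)(O[Si](CC)(CC)CC)C1(OCCO1)CCO[Si](CC)(CC)CC
F3 | step 13 | 3-methylbutanoate of F2 at the side-chain C1 (C8) hydroxyl | I/C(C)=C\[C@H]1OCC(=C)[C@@H]1[C@H](OC(=O)CC(C)C)C[C@@](C)(O[Si](CC)(CC)CC)C1(OCCO1)CCO[Si](CC)(CC)CC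
F4 | step 17 | (4Z,6R,7R,8R,10R)-1,1-(ethylenedioxy)-8-(3-methylbutanoyloxy)-3-oxo-10-(triethylsilyloxy)germacra-4,11(13)-dien-12,6-olide | C=C1C(=O)O[C@@H]2/C=C(/C)C(=O)CC3(OCCO3)[C@](C)(O[Si](CC)(CC)CC)C[C@@H](OC(=O)CC(C)C)[C@@H]12
F5 | step 7 | 2-[(2R)-2-(triethylsilyloxy)pent-4-yn-2-yl]-1,3-dithiane | C#CC[C@@](C)(O[Si](CC)(CC)CC)C1SCCCS1
F6 | step 7 | 2-{2-[(2R)-2-(triethylsilyloxy)pent-4-yn-2-yl]-1,3-dithian-2-yl}ethan-1-ol | C#CC[C@@](C)(O[Si](CC)(CC)CC)C1(CCO)SCCCS1
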